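## Retrosynthetic overview

1. Target 15 ⇐ 14 (phenol desilylation) ⇐ 13 (epimerisation at C4, alpha to the ketone) ⇐ aryllithium 11 + exo-aryl bicyclic lactone 10; this acyl substitution opens a temporary lactone ring and creates the aroyl group.
2. 10 ⇐ lactone 6 + aryl bromide 8: the aryl–C2 bond (oxolane numbering of the target: O1, C2 aryl, C3 CH2OH, C4 aroyl, C5) is made by decatungstate/nickel C(sp3)–H arylation.
3. Enabling feature: the ring oxygen O1 makes C2–H hydridic; in 6 the cis-fused lactone ring (C4–C(=O)–O–CH2–C3) deactivates the other ether methylene C5 (beta to the carbonyl) and folds the bicycle so that the aryl group enters on the convex face, trans to the C3 arm.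
4. 6 ⇐ hemiester 4 ⇐ meso anhydride 3 (alkaloid desymmetrisation sets the absolute configuration at C3) ⇐ furan-3,4-dicarboxylic acid 1.
5. Ring order: oxolane ring by furan hydrogenation (step 1); temporary anhydride ring (closed step 2, opened step 3); temporary lactone ring (closed step 4, opened step 7).

Key step: step 6

Assumption: quinidine is taken to direct methanol to the carbonyl of 3 that gives hemiester 4 as drawn; if the sense is the opposite, the pseudo-enantiomer quinine is used and nothing else changes.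

## Route

Step 1
Reactants: 1 furan-3,4-dicarboxylic acid
Product: 2 cis-oxolane-3,4-dicarboxylic acid (meso)
Conditions: H2 (50 bar), 5% Rh on Al2O3, H2O, 80 °C
Reagents that add atoms: none
Why: Heterogeneous catalytic hydrogenation of the electron-poor furan should deliver all hydrogens from the adsorbed face, so both carboxyl groups end up cis (meso diacid).

Step 2
Reactants: 2 cis-oxolane-3,4-dicarboxylic acid
Product: 3 cis-oxolane-3,4-dicarboxylic anhydride (meso)
Conditions: Ac2O, reflux; evaporation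
Reagents that add atoms: none
Why: Cyclodehydration; only the cis diacid can close the five-membered anhydride, and any trans acid should epimerise under these conditions and be drawn into the same product.

Step 3
Reactants: 3 cis-oxolane-3,4-dicarboxylic anhydride
Product: 4 (3S,4R)-4-(methoxycarbonyl)oxolane-3-carboxylic acid
Conditions: quinidine (1.1 equiv), MeOH (3 equiv), toluene, −55 °C; aqueous HCl work-up
Reagents that add atoms: methanol, CO
Why: Cinchona alkaloid-mediated desymmetrising methanolysis of a meso anhydride; the alkaloid acts as a chiral general base and selects one enantiotopic carbonyl, which fixes the absolute configuration of both ring stereocentres.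

Step 4
Reactants: 4 (3S,4R)-4-(methoxycarbonyl)oxolane-3-carboxylic acid
Product: 6 (1R,5S)-3,7-dioxabicyclo[3.3.0]octan-2-one, via hydroxy ester 5 (not isolated)
Conditions: BH3·SMe2, THF, 0 °C to rt; aqueous work-up; TsOH (cat.), toluene, 60 °C
Reagents that add atoms: none
Why: Borane reduces the carboxylic acid chemoselectively over the methyl ester, and the cis hydroxy ester should lactonise readily; no stereocentre is touched.

Step 5
Reactants: 7 5-bromo-2-methoxyphenol
Product: 8 (5-bromo-2-methoxyphenoxy)tri(propan-2-yl)silane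
Conditions: i-Pr3SiCl, imidazole, DMF, rt
Reagents that add atoms: triisopropylsilyl chloride, CC(C)[Si](Cl)(C(C)C)C(C)C
Why: Standard phenol silylation; the bulky silyl ether has no weak hydridic C–H bond and should survive both the photochemical coupling and the later aryllithium chemistry.

Step 6
Reactants: 6 (1R,5S)-3,7-dioxabicyclo[3.3.0]octan-2-one (3 equiv, excess to be recovered) and 8 (5-bromo-2-methoxyphenoxy)tri(propan-2-yl)silane
Product: 10 (1R,5R,6S)-6-[4-methoxy-3-(triisopropylsilyloxy)phenyl]-3,7-dioxabicyclo[3.3.0]octan-2-one, via alpha-oxy radical 9 (not isolated)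
Conditions: (n-Bu4N)4[W10O32] (2 mol%), NiBr2·DME (5 mol%), 4,4'-di-tert-butyl-2,2'-bipyridine (5 mol%), K3PO4 (1.1 equiv), degassed MeCN, 390 nm LEDs, rt
Reagents that add atoms: none
Why: Photoexcited decatungstate abstracts a hydrogen atom from C6–H of 6 (alpha to the ether oxygen O7) to give radical 9, which is captured by the aryl nickel bromide complex formed by oxidative addition of 8 to zerovalent nickel; reductive elimination from the resulting trivalent nickel species forms the aryl–C6 bond, the reduced polyoxometalate returns monovalent nickel to zerovalent nickel, and K3PO4 takes up HBr. The closest known reaction type is the decatungstate/nickel dual-catalytic C(sp3)–H arylation of tetrahydrofuran and related cyclic ethers with aryl bromides. No ring is closed; the oxolane and lactone rings of 6 are carried through intact. The new stereocentre C6 is under substrate control: the planar radical is met by nickel on the convex (exo) face of the cis-fused bicycle, so the aryl group should end up trans to the C5–C4 bond (6S). The selectivity needed is between the two ether methylenes C6 and C8 (and against C4–H2 and C1–H): the electrophilic abstractor prefers the most hydridic C–H, and C8 lies beta to the lactone carbonyl, C4 carries the acyloxy oxygen and C1–H is alpha to the carbonyl, so C6 should react first. The excess of 6 is meant to suppress a second abstraction at the new benzylic C–H of 10.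

Step 7
Reactants: 10 (1R,5R,6S)-6-[4-methoxy-3-(triisopropylsilyloxy)phenyl]-3,7-dioxabicyclo[3.3.0]octan-2-one and 8 (5-bromo-2-methoxyphenoxy)tri(propan-2-yl)silane
Product: 13 [(3R,4R,5S)-4-(hydroxymethyl)-5-[4-methoxy-3-(triisopropylsilyloxy)phenyl]oxolan-3-yl][4-methoxy-3-(triisopropylsilyloxy)phenyl]methanone, via aryllithium 11 (not isolated), via lithium lactolate 12 (not isolated)
Conditions: 8 (1.2 equiv), n-BuLi (1.2 equiv), THF, −78 °C; then 10, −78 °C; AcOH quench at −78 °C
Reagents that add atoms: none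
Why: Bromine–lithium exchange followed by acyl substitution at the lactone; the tetrahedral lithium lactolate should persist at −78 °C, so the ketone is released only on quench and a second addition is avoided; the ring stereocentres are untouched (C3/C4 still cis).

Step 8
Reactants: 13 the cis keto alcohol from step 7
Product: 14 [(3S,4R,5S)-4-(hydroxymethyl)-5-[4-methoxy-3-(triisopropylsilyloxy)phenyl]oxolan-3-yl][4-methoxy-3-(triisopropylsilyloxy)phenyl]methanone
Conditions: DBU (0.3 equiv), toluene, 40 °C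
Reagents that add atoms: none
Why: Base-mediated epimerisation by reversible deprotonation at C4 (alpha to the aryl ketone); the C3 stereocentre directs C4 to the thermodynamically preferred all-trans arrangement.

Step 9
Reactants: 14 the all-trans bis(silyl ether)
Product: 15 [(3S,4R,5S)-4-(hydroxymethyl)-5-(3-hydroxy-4-methoxyphenyl)oxolan-3-yl](3-hydroxy-4-methoxyphenyl)methanone (CNP0234761.1)
Conditions: n-Bu4NF (2.5 equiv), AcOH (3 equiv), THF, 0 °C
Reagents that add atoms: none
Why: Fluoride-mediated cleavage of both aryl silyl ethers; buffering with acetic acid keeps the medium near neutral so that the beta-alkoxy ketone and the C4 centre should be left alone.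

## Compound list

1 | furan-3,4-dicarboxylic acid | OC(=O)c1cocc1C(=O)O | starting material
2 | cis-oxolane-3,4-dicarboxylic acid (meso, 3R,4S) | OC(=O)[C@H]1COC[C@H]1C(=O)O | intermediate
3 | cis-oxolane-3,4-dicarboxylic anhydride (meso; 3,7-dioxabicyclo[3.3.0]octane-2,4-dione) | O=C1[C@H]2COC[C@H]2C(=O)O1 | intermediate
4 | (3S,4R)-4-(methoxycarbonyl)oxolane-3-carboxylic acid | COC(=O)[C@H]1COC[C@H]1C(=O)O | intermediate
5 | methyl (3R,4R)-4-(hydroxymethyl)oxolane-3-carboxylate | COC(=O)[C@H]1COC[C@H]1CO | intermediate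
6 | (1R,5S)-3,7-dioxabicyclo[3.3.0]octan-2-one | O=C1[C@H]2COC[C@H]2CO1 | intermediate
7 | 5-bromo-2-methoxyphenol | COc1ccc(Br)cc1O | starting material
8 | (5-bromo-2-methoxyphenoxy)tri(propan-2-yl)silane | COc1ccc(Br)cc1O[Si](C(C)C)(C(C)C)C(C)C | intermediate
9 | (1R,5S)-2-oxo-3,7-dioxabicyclo[3.3.0]octan-6-yl radical | O=C1[C@H]2CO[CH][C@H]2CO1 | intermediate
10 | (1R,5R,6S)-6-[4-methoxy-3-(triisopropylsilyloxy)phenyl]-3,7-dioxabicyclo[3.3.0]octan-2-one | O=C1[C@H]2CO[C@H](c3ccc(OC)c(O[Si](C(C)C)(C(C)C)C(C)C)c3)[C@H]2CO1 | intermediate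
11 | [4-methoxy-3-(triisopropylsilyloxy)phenyl]lithium | [Li]c1ccc(OC)c(O[Si](C(C)C)(C(C)C)C(C)C)c1 | intermediate
12 | lithium (1R,5R,6S)-2,6-bis[4-methoxy-3-(triisopropylsilyloxy)phenyl]-3,7-dioxabicyclo[3.3.0]octan-2-olate | [Li]OC1(c2ccc(OC)c(O[Si](C(C)C)(C(C)C)C(C)C)c2)[C@H]2CO[C@H](c3ccc(OC)c(O[Si](C(C)C)(C(C)C)C(C)C)c3)[C@H]2CO1 | intermediate
13 | [(3R,4R,5S)-4-(hydroxymethyl)-5-[4-methoxy-3-(triisopropylsilyloxy)phenyl]oxolan-3-yl][4-methoxy-3-(triisopropylsilyloxy)phenyl]methanone | O=C(c1ccc(OC)c(O[Si](C(C)C)(C(C)C)C(C)C)c1)[C@H]1CO[C@H](c2ccc(OC)c(O[Si](C(C)C)(C(C)C)C(C)C)c2)[C@H]1CO | intermediate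
14 | [(3S,4R,5S)-4-(hydroxymethyl)-5-[4-methoxy-3-(triisopropylsilyloxy)phenyl]oxolan-3-yl][4-methoxy-3-(triisopropylsilyloxy)phenyl]methanone | O=C(c1ccc(OC)c(O[Si](C(C)C)(C(C)C)C(C)C)c1)[C@@H]1CO[C@H](c2ccc(OC)c(O[Si](C(C)C)(C(C)C)C(C)C)c2)[C@H]1CO | intermediate
15 | [(3S,4R,5S)-4-(hydroxymethyl)-5-(3-hydroxy-4-methoxyphenyl)oxolan-3-yl](3-hydroxy-4-methoxyphenyl)methanone | O=C(c1ccc(OC)c(O)c1)[C@@H]1CO[C@H](c2ccc(OC)c(O)c2)[C@H]1CO | target

## Summary

Total step count: 9. Longest linear sequence: 8 steps (steps 1–4, then 6–9); step 5 is a one-step side branch.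

Steps most likely to fail, with fallbacks:

**Step 6.** Hydrogen abstraction may also occur at the other ether methylene, giving poor site selectivity, and oxidative addition of the electron-rich aryl bromide may be slow. The fallback sets out from 8 and comes back at 13, and builds the aryl-bearing carbon from an aldehyde instead of a C–H bond:
- 8 is lithiated (n-BuLi) and formylated with DMF to 4-methoxy-3-(triisopropylsilyloxy)benzaldehyde F1.
- F1 is condensed with propane-1,3-dithiol (BF3·OEt2) to 2-[4-methoxy-3-(triisopropylsilyloxy)phenyl]-1,3-dithiane F2.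
- The 2-lithio derivative of F2 (n-BuLi, THF, −78 °C) adds 1,4 to (5R)-5-[(1R,2S,5R)-menthyloxy]furan-2(5H)-one F3, anti to the menthyloxy group. The lactone enolate is trapped in the same flask by aldol addition to a second equivalent of F1, giving the 3,4-trans-4,5-trans lactone adduct F4 (carbinol configuration immaterial).
- LiAlH4 reduces the lactone and acetal carbons with loss of menthol to the triol F5.
- Catalytic TsOH ionises the para-methoxybenzylic alcohol and the primary hydroxyl that stems from the acetal carbon closes the oxolane, aryl trans to the hydroxymethyl arm, giving the dithiane-masked cis keto alcohol F6.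
- MeI, CaCO3 in aqueous MeCN removes the dithiane and gives 13.

**Step 7.** Enolisation of the lactone or a second addition to the released ketone may compete with mono-addition. The fallback sets out from 10 and comes back at 13, and forms the ketone at the aldehyde oxidation level:
- i-Bu2AlH (CH2Cl2, −78 °C) reduces 10 to the lactol (1R,5R,6S)-6-[4-methoxy-3-(triisopropylsilyloxy)phenyl]-3,7-dioxabicyclo[3.3.0]octan-2-ol F7.
- Aryllithium 11 (2.5 equiv) adds to the open hydroxy aldehyde form to give the benzylic/primary diol F8.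
- MnO2 (CH2Cl2) oxidises only the electron-rich benzylic alcohol, giving 13.

**Step 8.** Equilibration may stall because ring–chain tautomerism withholds the cis isomer from enolisation, or base may open the oxolane by beta-elimination. The fallback sets out from 10 and comes back at 15, and sets the trans relationship before the ketone exists:
- NaOMe in MeOH opens the lactone and epimerises the ester alpha-carbon; the trans hydroxy ester methyl (3S,4R,5S)-4-(hydroxymethyl)-5-[4-methoxy-3-(triisopropylsilyloxy)phenyl]oxolane-3-carboxylate F9 cannot relactonise and should accumulate.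
- t-BuMe2SiCl/imidazole gives the silyl ether F10.
- MeNHOMe·HCl/i-PrMgCl gives the N-methoxy-N-methyl amide F11.
- Aryllithium 11 gives the all-trans silyl-protected ketone F12.
- n-Bu4NF/AcOH removes all three silyl groups to give 15.

Further compounds
F1 | step 6 | 4-methoxy-3-(triisopropylsilyloxy)benzaldehyde | O=Cc1ccc(OC)c(O[Si](C(C)C)(C(C)C)C(C)C)c1
F2 | step 6 | 2-[4-methoxy-3-(triisopropylsilyloxy)phenyl]-1,3-dithiane | COc1ccc(C2SCCCS2)cc1O[Si](C(C)C)(C(C)C)C(C)C
F3 | step 6 | (5R)-5-[(1R,2S,5R)-menthyloxy]furan-2(5H)-one | O=C1C=C[C@H](O[C@@H]2C[C@H](C)CC[C@H]2C(C)C)O1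
F4 | step 6 | (3S,4R,5R)-3-{hydroxy[4-methoxy-3-(triisopropylsilyloxy)phenyl]methyl}-4-{2-[4-methoxy-3-(triisopropylsilyloxy)phenyl]-1,3-dithian-2-yl}-5-[(1R,2S,5R)-menthyloxy]oxolan-2-one (3,4-trans, 4,5-trans; carbinol centre undefined) | O=C1O[C@@H](O[C@@H]2C[C@H](C)CC[C@H]2C(C)C)[C@H](C2(c3ccc(OC)c(O[Si](C(C)C)(C(C)C)C(C)C)c3)SCCCS2)[C@H]1C(O)c1ccc(OC)c(O[Si](C(C)C)(C(C)C)C(C)C)c1
F5 | step 6 | (2R,3R)-2-{hydroxy[4-methoxy-3-(triisopropylsilyloxy)phenyl]methyl}-3-{2-[4-methoxy-3-(triisopropylsilyloxy)phenyl]-1,3-dithian-2-yl}butane-1,4-diol (carbinol centre undefined) | OC[C@H](C(O)c1ccc(OC)c(O[Si](C(C)C)(C(C)C)C(C)C)c1)[C@H](CO)C1(c2ccc(OC)c(O[Si](C(C)C)(C(C)C)C(C)C)c2)SCCCS1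
F6 | step 6 | [(2S,3R,4R)-2-[4-methoxy-3-(triisopropylsilyloxy)phenyl]-4-{2-[4-methoxy-3-(triisopropylsilyloxy)phenyl]-1,3-dithian-2-yl}oxolan-3-yl]methanol | C1(c2ccc(OC)c(O[Si](C(C)C)(C(C)C)C(C)C)c2)(SCCCS1)[C@H]1CO[C@H](c2ccc(OC)c(O[Si](C(C)C)(C(C)C)C(C)C)c2)[C@H]1CO
F7 | step 7 | (1R,5R,6S)-6-[4-methoxy-3-(triisopropylsilyloxy)phenyl]-3,7-dioxabicyclo[3.3.0]octan-2-ol (lactol centre undefined) | OC1[C@H]2CO[C@H](c3ccc(OC)c(O[Si](C(C)C)(C(C)C)C(C)C)c3)[C@H]2CO1
F8 | step 7 | [(3R,4R,5S)-4-(hydroxymethyl)-5-[4-methoxy-3-(triisopropylsilyloxy)phenyl]oxolan-3-yl][4-methoxy-3-(triisopropylsilyloxy)phenyl]methanol (carbinol centre undefined) | OC(c1ccc(OC)c(O[Si](C(C)C)(C(C)C)C(C)C)c1)[C@H]1CO[C@H](c2ccc(OC)c(O[Si](C(C)C)(C(C)C)C(C)C)c2)[C@H]1CO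
F9 | step 8 | methyl (3S,4R,5S)-4-(hydroxymethyl)-5-[4-methoxy-3-(triisopropylsilyloxy)phenyl]oxolane-3-carboxylate | COC(=O)[C@@H]1CO[C@H](c2ccc(OC)c(O[Si](C(C)C)(C(C)C)C(C)C)c2)[C@H]1CO
F10 | step 8 | methyl (3S,4R,5S)-4-[(tert-butyldimethylsilyloxy)methyl]-5-[4-methoxy-3-(triisopropylsilyloxy)phenyl]oxolane-3-carboxylate | COC(=O)[C@@H]1CO[C@H](c2ccc(OC)c(O[Si](C(C)C)(C(C)C)C(C)C)c2)[C@H]1CO[Si](C)(C)C(C)(C)C
F11 | step 8 | (3S,4R,5S)-4-[(tert-butyldimethylsilyloxy)methyl]-N-methoxy-5-[4-methoxy-3-(triisopropylsilyloxy)phenyl]-N-methyloxolane-3-carboxamide | CON(C)C(=O)[C@@H]1CO[C@H](c2ccc(OC)c(O[Si](C(C)C)(C(C)C)C(C)C)c2)[C@H]1CO[Si](C)(C)C(C)(C)C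
F12 | step 8 | [(3S,4R,5S)-4-[(tert-butyldimethylsilyloxy)methyl]-5-[4-methoxy-3-(triisopropylsilyloxy)phenyl]oxolan-3-yl][4-methoxy-3-(triisopropylsilyloxy)phenyl]methanone | O=C(c1ccc(OC)c(O[Si](C(C)C)(C(C)C)C(C)C)c1)[C@@H]1CO[C@H](c2ccc(OC)c(O[Si](C(C)C)(C(C)C)C(C)C)c2)[C@H]1CO[Si](C)(C)C(C)(C)C
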